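I had no constants for this flask, so I asked what the earlier runs could give in their place.

| setting | violet | grey | red | larch | maple | cedar | ash |
|---|---|---|---|---|---|---|---|
| starting material | 10 mM | 10 mM | 10 mM | 10 mM | 10 mM | 10 mM | 10 mM |
| reagent | 7.4 mM | 16 mM | 11 mM | 11.0 mM | 11.0 mM | 11.0 mM | 11.0 mM |
| capture agent | 1 mM | 1 mM | 1.5 mM | 1.00 mM | 1.00 mM | 1.00 mM | 1.00 mM |
| temperature | 45 °C | 78 °C | 45 °C | 50 °C | 90 °C | 70 °C | 30 °C |
| remark | run made earlier | run made earlier | run made earlier |  |  |  |  |
| time |  |  |  | 3.0 min | 3.0 min | 3.0 min | 3.0 min |

| run | time / s | target / % | side product / % | trapped intermediate / % |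
|---|---|---|---|---|
| violet | 10.0 | 0 | 0 | 2 |
| violet | 15.0 | 2 | 0 | 3 |
| violet | 30.0 | 4 | 5 | 0 |
| violet | 60.0 | 15 | 3 | 3 |
| violet | 120 | 23 | 6 | 4 |
| grey | 10.0 | 21 | 6 | 5 |
| grey | 15.0 | 28 | 12 | 8 |
| grey | 20.0 | 27 | 16 | 7 |
| grey | 30.0 | 27 | 18 | 12 |
| red | 10.0 | 0 | 2 | 0 |
| red | 15.0 | 6 | 3 | 0 |
| red | 30.0 | 12 | 3 | 4 |
| red | 60.0 | 19 | 4 | 2 |
| red | 120 | 31 | 7 | 5 |

(each reading ± 1.5 percentage points)

- percent here means starting material units held: one side product counts as two
- what was read earlier has a scatter of 1.5 percentage points, one standard deviation
- candidate steps: starting material + reagent <-> open intermediate; open intermediate <-> target; starting material + open intermediate -> side product; open intermediate + capture agent -> trapped intermediate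

1. the flask that comes out highest in share of target in all that became target or side product or trapped intermediate, or "all alike" when all lie within 1.5 percentage points (larch / maple / cedar / ash / all alike)
2. share of target in all that became target or side product or trapped intermediate, larch
3. share of target in all that became target or side product or trapped intermediate, maple
4. share of target in all that became target or side product or trapped intermediate, cedar
5. share of target in all that became target or side product or trapped intermediate, ash

I followed one molecule of starting material in slow motion. In the first instants it has to meet reagent and become open intermediate, and the violet run read 0% target at 10.0 s. In the middle, the open intermediate stands at a fork: it closes to target, or a second starting material takes it to side product, or capture agent takes it to trapped intermediate. Of these exits, the side exit depends on c(starting material), so its odds against target shrink as the flask proceeds.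

I therefore pooled the last readings of the violet and red runs, both at 45 °C. Halfway between the charge and what those readings left, c(starting material) was 8.10 mM. Scaling this by target over side product gave 33.6 mM. I call this c*, the even concentration: the c(starting material) at which side product and target grow alike, a selectivity factor written as a concentration. Trapped intermediate per target read 0.167, which I call v. The share of target is then 1/(1 + c/c* + v), which gave 71.1%.

The end of a run is a different matter. In the grey run, target read 28% at 15.0 s and 27% at 30.0 s, while side product rose from 12% to 18%, so target seemed to be running back and the share read 47.4%. The fork rule does not cover that, so I committed to it for larch at 50 °C and to about 71.1% there. I expected cedar and maple to lie near or below the grey share, and I had no reading for ash.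

The forecast named ash, with ash at 71% (62% to 80%), larch 66% (58% to 73%), cedar 50% (39% to 61%) and maple 39% (27% to 52%). Its words were: “What hurts in the grey run is time.” My larch figure stood above its figure.

The highest flask was larch at 72.3%, with ash at 58.6%, cedar at 32.6% and maple at 3.85%. At the end, maple held 3.26% target against 71.5% side product. Larch kept 34% of its starting material, so its halfway c was 6.68 mM, and c* with v gives 73.2%.

    starting material + reagent ⇌ open intermediate (K = 82.0 /M, k = 3.40 /M/s, Ea = 61.0 kJ/mol, ΔH = 5.00 kJ/mol)
    open intermediate ⇌ target (K = 3.00, k = 1.20 /s, Ea = 84.0 kJ/mol, ΔH = −80.0 kJ/mol)
    starting material + open intermediate → side product (k = 3.90 /M/s, Ea = 37.0 kJ/mol)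
    open intermediate + capture agent → trapped intermediate (k = 46.0 /M/s, Ea = 41.0 kJ/mol)
    (constants at 70 °C)

The neighbouring flask is larch with 19 mM reagent. In that flask 14% of the starting material was left, so the halfway c was 5.70 mM, and c* with v held as read gives 74.8%. The computed share was 76.9%, above that figure.

The earlier runs and the new flask are simulated for an exercise, and the scatter is random.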